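**Plan**

- Retrosynthesis first cuts the aryl–carbonyl bond of the benzophenone (an aryl anion between the two phenol oxygens plus a benzoyl donor). It then cuts two bonds of the benzene ring, C(OH)–C(prenyl) on one side and C(OMe)–C(prenyl) on the other, to reach a 3-siloxy-2-prenylcyclobutenone and a prenylated methyl ynol ether.
- Enabling feature: a benzene ring whose OMe carbon is flanked by two prenyl-bearing carbons, with the remaining three carbons O-bearing, H-bearing (later benzoyl) and O-bearing. The three oxygenated carbons map onto a ketene carbonyl carbon, a silyl enol ether carbon and an ynol ether carbon.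
- Forward: ester homologation gives a silyl ynol ether, ketene [2+2] cycloaddition gives the four-membered ring, and alkylation of methoxyacetylide gives the second two-carbon piece. The benzannulation builds the only new ring (the arene). The phenyl ring arrives intact with a Weinreb amide after desilylation, MOM protection and ortho-lithiation.
- Stereochemistry: none to set; the target is achiral and both alkenes carry geminal methyl groups.

Key step: step 4

Remark: ketene is taken to be generated on demand by pyrolysis of acetone and passed as a gas into the reaction, so acetone counts as the starting material of step 2.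

**Route**

Step 1
Reactants: 1 ethyl 4-methylpent-3-enoate
Product: 4 5-methyl-1-[(triisopropylsilyl)oxy]hex-4-en-1-yne, via lithium dibromo enolate 2 (not isolated), via lithium ynolate 3 (not isolated)
Conditions: CH2Br2, LiTMP (lithium 2,2,6,6-tetramethylpiperidide), THF, −78 °C; LiN(SiMe3)2; n-BuLi, −78 °C to rt; i-Pr3SiCl, −78 °C to rt
Reagents that add atoms: dibromomethane, BrCBr; chlorotriisopropylsilane, CC(C)[Si](Cl)(C(C)C)C(C)C
Why: Kowalski ester homologation, in which LiCHBr2 adds to the ester, bromine–lithium exchange on enolate 2 triggers 1,2-migration of the alkyl group to ynolate 3, and the bulky silyl chloride traps 3 on oxygen to give a stable silyl ynol ether.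

Step 2
Reactants: 4 5-methyl-1-[(triisopropylsilyl)oxy]hex-4-en-1-yne; 5 acetone
Product: 7 2-(3-methylbut-2-en-1-yl)-3-[(triisopropylsilyl)oxy]cyclobut-2-en-1-one, via ketene 6 (not isolated)
Conditions: acetone vapour over a glowing NiCr wire (ketene lamp); ketene stream into 4, MeCN, 0 °C to rt
Reagents that add atoms: none
Why: Regioselective thermal [2+2] cycloaddition of ketene with an electron-rich silyl ynol ether, whose oxygen-remote carbon bonds to the ketene carbonyl carbon, is the established entry to 3-siloxycyclobutenones and should leave the isolated trisubstituted alkene untouched.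

Step 3
Reactants: 8 chloroacetaldehyde dimethyl acetal; 9 1-bromo-3-methylbut-2-ene
Product: 11 1-methoxy-5-methylhex-4-en-1-yne, via sodium methoxyethynide 10 (not isolated)
Conditions: NaNH2 (3.0 equiv), liq. NH3, −33 °C; then 9, THF, −78 to −33 °C; NH4Cl
Reagents that add atoms: none
Why: Twofold amide-induced elimination of the chloroacetal gives the metalated alkoxyacetylene, which should undergo SN2 C-alkylation at the primary carbon of the allylic bromide, the exact three equivalents of amide leaving no strong base to isomerise the skipped enyne.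

Step 4
Reactants: 7 2-(3-methylbut-2-en-1-yl)-3-[(triisopropylsilyl)oxy]cyclobut-2-en-1-one; 11 1-methoxy-5-methylhex-4-en-1-yne
Product: 16 3-methoxy-2,4-bis(3-methylbut-2-en-1-yl)-5-[(triisopropylsilyl)oxy]phenol, via siloxy vinylketene 12 (not isolated), via vinylcyclobutenone 13 (not isolated), via dienylketene 14 (not isolated), via cyclohexadienone 15 (not isolated)
Conditions: 11 (2 equiv), toluene, 80 °C then 110 °C, sealed tube, argon
Reagents that add atoms: none
Why: Heating opens 7 by 4-electron conrotatory cleavage of its C1–C4 bond to vinylketene 12, whose ketene C=C adds ynol ether 11 in a [2+2] cycloaddition to give 13; a second 4-electron opening gives dienylketene 14, 6-electron disrotatory electrocyclisation gives dienone 15, and enolisation gives phenol 16. The closest known reaction type is the Danheiser benzannulation of cyclobutenones with alkoxy- or siloxyalkynes, including 3-siloxycyclobutenones as resorcinol precursors. The benzene ring is closed in the 6-electron electrocyclisation, which re-joins the former carbonyl and CH2 carbons of 7 after the two alkyne carbons have been inserted between the carbonyl carbon and the prenyl-bearing carbon. No stereocentre is created, the quaternary carbon of 13 being lost again on ring opening. The step needs the [2+2] regiochemistry that places OMe between the two prenyl-bearing carbons, and this follows from the polarisation of the ynol ether, whose oxygen-remote carbon is the nucleophile that bonds to the electrophilic ketene carbonyl carbon. It also needs the ketene to choose the alkyne over the alkenes and over itself, which the electron-rich triple bond, the poor ketenophilicity of trisubstituted alkenes, the excess of 11 and the inability of a methyl ynol ether to fragment by retro-ene loss of an alkene should secure.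

Step 5
Reactants: 16 3-methoxy-2,4-bis(3-methylbut-2-en-1-yl)-5-[(triisopropylsilyl)oxy]phenol
Product: 17 5-methoxy-4,6-bis(3-methylbut-2-en-1-yl)benzene-1,3-diol
Conditions: Bu4NF, AcOH, THF, 0 °C to rt
Reagents that add atoms: none
Why: Fluoride-induced cleavage of the aryl silyl ether is driven by the strong Si–F bond, and the acetic acid buffer keeps the electron-rich resorcinol protonated and so less prone to oxidation.

Step 6
Reactants: 17 5-methoxy-4,6-bis(3-methylbut-2-en-1-yl)benzene-1,3-diol
Product: 18 3-methoxy-1,5-bis(methoxymethoxy)-2,4-bis(3-methylbut-2-en-1-yl)benzene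
Conditions: MOMCl, i-Pr2NEt, CH2Cl2, 0 °C to rt
Reagents that add atoms: chloromethyl methyl ether, COCCl
Why: Williamson-type O-alkylation of both phenols under Hünig base installs two base-stable acetal ethers that are strong ortho-directing groups for the next step.

Step 7
Reactants: 18 3-methoxy-1,5-bis(methoxymethoxy)-2,4-bis(3-methylbut-2-en-1-yl)benzene; 19 N-methoxy-N-methylbenzamide
Product: 22 [4-methoxy-2,6-bis(methoxymethoxy)-3,5-bis(3-methylbut-2-en-1-yl)phenyl](phenyl)methanone, via aryllithium 20 (not isolated), via lithium hemiaminal adduct 21 (not isolated)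
Conditions: n-BuLi, THF, −20 to 0 °C; then 19, −78 °C to rt; H2O
Reagents that add atoms: none
Why: Directed ortho-metalation at the only ring hydrogen, which lies between two cooperating OMOM groups and should therefore be removed faster than the benzylic-allylic prenyl hydrogens, followed by Weinreb ketone synthesis in which the chelated adduct 21 prevents over-addition.

Step 8
Reactants: 22 [4-methoxy-2,6-bis(methoxymethoxy)-3,5-bis(3-methylbut-2-en-1-yl)phenyl](phenyl)methanone
Product: 23 [2,6-dihydroxy-4-methoxy-3,5-bis(3-methylbut-2-en-1-yl)phenyl](phenyl)methanone (CNP0289865.0)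
Conditions: 3 M aq. HCl, MeOH, 40 °C
Reagents that add atoms: none
Why: Acid-catalysed acetal exchange with methanol releases both phenols as dimethoxymethane is formed, and the mild acid together with the deactivating ortho-benzoyl group should keep the phenols from cyclising onto the prenyl alkenes to chromans.

**Compound list**

1 | ethyl 4-methylpent-3-enoate | CCOC(=O)CC=C(C)C | starting material
2 | lithium 1,1-dibromo-5-methylhexa-1,4-dien-2-olate | [Li+].[O-]C(=C(Br)Br)CC=C(C)C | intermediate
3 | lithium 5-methylhex-4-en-1-yn-1-olate | [Li+].[O-]C#CCC=C(C)C | intermediate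
4 | 5-methyl-1-[(triisopropylsilyl)oxy]hex-4-en-1-yne | CC(C)=CCC#CO[Si](C(C)C)(C(C)C)C(C)C | intermediate
5 | acetone | CC(C)=O | starting material
6 | ketene (ethenone) | C=C=O | intermediate
7 | 2-(3-methylbut-2-en-1-yl)-3-[(triisopropylsilyl)oxy]cyclobut-2-en-1-one | O=C1CC(O[Si](C(C)C)(C(C)C)C(C)C)=C1CC=C(C)C | intermediate
8 | chloroacetaldehyde dimethyl acetal (2-chloro-1,1-dimethoxyethane) | COC(CCl)OC | starting material
9 | 1-bromo-3-methylbut-2-ene (prenyl bromide) | CC(C)=CCBr | starting material
10 | sodium methoxyethynide | [Na+].[C-]#COC | intermediate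
11 | 1-methoxy-5-methylhex-4-en-1-yne | COC#CCC=C(C)C | intermediate
12 | 2-(3-methylbut-2-en-1-yl)-3-[(triisopropylsilyl)oxy]buta-1,3-dien-1-one | O=C=C(CC=C(C)C)C(=C)O[Si](C(C)C)(C(C)C)C(C)C | intermediate
13 | 3-methoxy-2,4-bis(3-methylbut-2-en-1-yl)-4-{1-[(triisopropylsilyl)oxy]ethenyl}cyclobut-2-en-1-one (racemic) | O=C1C(CC=C(C)C)=C(OC)C1(CC=C(C)C)C(=C)O[Si](C(C)C)(C(C)C)C(C)C | intermediate
14 | (3E)-3-methoxy-2,4-bis(3-methylbut-2-en-1-yl)-5-[(triisopropylsilyl)oxy]hexa-1,3,5-trien-1-one | O=C=C(CC=C(C)C)/C(OC)=C(CC=C(C)C)\C(=C)O[Si](C(C)C)(C(C)C)C(C)C | intermediate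
15 | 3-methoxy-2,4-bis(3-methylbut-2-en-1-yl)-5-[(triisopropylsilyl)oxy]cyclohexa-2,4-dien-1-one | O=C1CC(O[Si](C(C)C)(C(C)C)C(C)C)=C(CC=C(C)C)C(OC)=C1CC=C(C)C | intermediate
16 | 3-methoxy-2,4-bis(3-methylbut-2-en-1-yl)-5-[(triisopropylsilyl)oxy]phenol | Oc1cc(O[Si](C(C)C)(C(C)C)C(C)C)c(CC=C(C)C)c(OC)c1CC=C(C)C | intermediate
17 | 5-methoxy-4,6-bis(3-methylbut-2-en-1-yl)benzene-1,3-diol | COc1c(CC=C(C)C)c(O)cc(O)c1CC=C(C)C | intermediate
18 | 3-methoxy-1,5-bis(methoxymethoxy)-2,4-bis(3-methylbut-2-en-1-yl)benzene | COCOc1cc(OCOC)c(CC=C(C)C)c(OC)c1CC=C(C)C | intermediate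
19 | N-methoxy-N-methylbenzamide | CON(C)C(=O)c1ccccc1 | starting material
20 | [4-methoxy-2,6-bis(methoxymethoxy)-3,5-bis(3-methylbut-2-en-1-yl)phenyl]lithium | [Li]c1c(OCOC)c(CC=C(C)C)c(OC)c(CC=C(C)C)c1OCOC | intermediate
21 | lithium [4-methoxy-2,6-bis(methoxymethoxy)-3,5-bis(3-methylbut-2-en-1-yl)phenyl][methoxy(methyl)amino](phenyl)methanolate (racemic) | [Li+].[O-]C(c1ccccc1)(N(C)OC)c1c(OCOC)c(CC=C(C)C)c(OC)c(CC=C(C)C)c1OCOC | intermediate
22 | [4-methoxy-2,6-bis(methoxymethoxy)-3,5-bis(3-methylbut-2-en-1-yl)phenyl](phenyl)methanone | COCOc1c(C(=O)c2ccccc2)c(OCOC)c(CC=C(C)C)c(OC)c1CC=C(C)C | intermediate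
23 | [2,6-dihydroxy-4-methoxy-3,5-bis(3-methylbut-2-en-1-yl)phenyl](phenyl)methanone | COc1c(CC=C(C)C)c(O)c(C(=O)c2ccccc2)c(O)c1CC=C(C)C | target

**Step count and risks**

Total step count: 8. Longest linear sequence: 7 steps (steps 1, 2, 4, 5, 6, 7, 8, from ester 1); step 3 is a one-step side branch.

Steps most likely to fail:

1. Step 4. The siloxy vinylketene may be consumed by dimerisation or by acylating the phenolic product before the methyl ynol ether captures it, or the volatile ynol ether may oligomerise at the temperature needed for the second ring opening. The fallback sets out from cyclobutenone 7 and silyl ynol ether 4 (already made in step 1) and comes back at 18. Heating 7 with 4 in toluene at 80 to 110 °C forms the same two ring bonds with a more nucleophilic, non-volatile ketenophile and should give 2,4-bis(3-methylbut-2-en-1-yl)-3,5-bis[(triisopropylsilyl)oxy]phenol F1. Bu4NF/AcOH then removes both silyl groups to give the symmetrical 2,4-bis(3-methylbut-2-en-1-yl)benzene-1,3,5-triol F2. Two equivalents of MOMCl with i-Pr2NEt should protect the two equivalent, less hindered hydroxyls and leave the one flanked by both prenyl groups free, giving 3,5-bis(methoxymethoxy)-2,6-bis(3-methylbut-2-en-1-yl)phenol F3. MeI/K2CO3 in acetone methylates that hydroxyl to give 18.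

2. Step 3. The skipped enyne has a CH2 that is both propargylic and allylic and may undergo base-mediated prototropic isomerisation in the amide/ammonia medium, or the acetylide may attack the tertiary allylic terminus. The fallback sets out from prenyl bromide 9 and comes back at 11. Trichloroethylene is treated with MeOH/KH in THF to give (E)-1,2-dichloro-1-methoxyethene F4. Two equivalents of n-BuLi at −78 °C convert it into lithium methoxyethynide F5 in a medium free of ammonia and amide. Addition of 9 and DMPU, −78 °C to rt, then gives 11.

3. Step 7. The doubly ortho-substituted aryllithium may add only slowly to the Weinreb amide and instead act as a base on its N-methoxy group, fragmenting the amide with loss of formaldehyde and returning the arene on work-up. The fallback sets out from 18 and comes back at 22. Aryllithium 20, generated as in step 7, is quenched with benzaldehyde, a smaller and more electrophilic partner, to give lithium [4-methoxy-2,6-bis(methoxymethoxy)-3,5-bis(3-methylbut-2-en-1-yl)phenyl](phenyl)methanolate F6. Aqueous work-up gives the racemic [4-methoxy-2,6-bis(methoxymethoxy)-3,5-bis(3-methylbut-2-en-1-yl)phenyl](phenyl)methanol F7. MnO2 in CH2Cl2 should oxidise this doubly benzylic alcohol to 22 without touching the prenyl alkenes.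

Further compounds
F1 | step 4 | 2,4-bis(3-methylbut-2-en-1-yl)-3,5-bis[(triisopropylsilyl)oxy]phenol | Oc1cc(O[Si](C(C)C)(C(C)C)C(C)C)c(CC=C(C)C)c(O[Si](C(C)C)(C(C)C)C(C)C)c1CC=C(C)C
F2 | step 4 | 2,4-bis(3-methylbut-2-en-1-yl)benzene-1,3,5-triol | Oc1cc(O)c(CC=C(C)C)c(O)c1CC=C(C)C
F3 | step 4 | 3,5-bis(methoxymethoxy)-2,6-bis(3-methylbut-2-en-1-yl)phenol | COCOc1cc(OCOC)c(CC=C(C)C)c(O)c1CC=C(C)C
F4 | step 3 | (E)-1,2-dichloro-1-methoxyethene | CO/C(Cl)=C\Cl
F5 | step 3 | lithium methoxyethynide | [Li+].[C-]#COC
F6 | step 7 | lithium [4-methoxy-2,6-bis(methoxymethoxy)-3,5-bis(3-methylbut-2-en-1-yl)phenyl](phenyl)methanolate (racemic) | [Li+].[O-]C(c1ccccc1)c1c(OCOC)c(CC=C(C)C)c(OC)c(CC=C(C)C)c1OCOC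
F7 | step 7 | [4-methoxy-2,6-bis(methoxymethoxy)-3,5-bis(3-methylbut-2-en-1-yl)phenyl](phenyl)methanol (racemic) | OC(c1ccccc1)c1c(OCOC)c(CC=C(C)C)c(OC)c(CC=C(C)C)c1OCOC
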